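**Plan**
1. Cuts, in retrosynthetic order: the four protective phenol O–benzyl bonds; the acyl–oxygen bond O1–C2 of both γ-butyrolactones; both ring bonds C4–C5 at once; the aryl–aryl bond between the carbons ortho to the two inner phenolic oxygens; the C=C bond of each half.
2. Enabling feature: in each lactone ring the C4–H carbon carries the ring C5H2–O carbon and an arylmethyl group. It is bonded to the tertiary carbinol C3, whose other ring neighbour is the carbonyl C2. C4, C3 and C2 are therefore C3, C2 and C1 of a 2,3-epoxy alcohol, and C5 is a carbon nucleophile added at C3 (vinyl, a masked CH2OH).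
3. Forward: four vanillin-type building blocks give two bromo-substituted Z-allylic alcohols, which a Suzuki–Miyaura coupling joins unsymmetrically. Both olefins are then epoxidised and both epoxides opened by vinyl. Both lactone rings close last, together, after C1 oxidation and vinyl cleavage.
4. Stereochemistry: the Z geometry and L-(+)-tartrate-controlled epoxidation set each epoxide as (2S,3R). Anti opening inverts C3 and leaves the C2–O bond alone, which gives (3R,4R) in each lactone. No later step touches these centres.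

Key step: step 15

Remark: the biaryl bond has only two ortho substituents (the oxygen functions), so rotation about it is taken as free and it is not counted as a stereo element.

**Step 1**
Reactants: 1 5-bromovanillin; 2 benzyl bromide
Product: 3 4-benzyloxy-3-bromo-5-methoxybenzaldehyde
Conditions: K2CO3, DMF, 60 °C
Reagents that add atoms: none
Why: Williamson ether synthesis on the acidic phenol; the benzyl ether tolerates the bases, hydrides, organometallics and oxidants that follow and leaves only in the final hydrogenolysis.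

**Step 2**
Reactants: 3 4-benzyloxy-3-bromo-5-methoxybenzaldehyde
Product: 4 (4-benzyloxy-3-bromo-5-methoxyphenyl)methanol
Conditions: NaBH4, MeOH–THF, 0 °C
Reagents that add atoms: none
Why: Borohydride reduction of an aromatic aldehyde, which leaves the aryl bromide and the benzyl ether untouched.

**Step 3**
Reactants: 4 (4-benzyloxy-3-bromo-5-methoxyphenyl)methanol
Product: 5 4-benzyloxy-3-bromo-5-methoxybenzyl bromide
Conditions: PBr3, CH2Cl2, 0 °C
Reagents that add atoms: phosphorus tribromide, BrP(Br)Br
Why: Bromination of an electron-rich benzylic alcohol through its phosphite ester with SN2 displacement by bromide; the labile bromide is used at once.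

**Step 4**
Reactants: 5 4-benzyloxy-3-bromo-5-methoxybenzyl bromide; 6 methyl bis(2,2,2-trifluoroethyl)phosphonoacetate
Product: 7 methyl 3-(4-benzyloxy-3-bromo-5-methoxyphenyl)-2-[bis(2,2,2-trifluoroethoxy)phosphoryl]propanoate (racemic)
Conditions: NaH, DMF, 0 °C → rt (6 in 1.5-fold excess)
Reagents that add atoms: none
Why: SN2 C-alkylation of the stabilised sodium phosphonoacetate with a benzylic bromide, the excess of 6 holding back a second alkylation; the new α-stereocentre is racemic and disappears in step 6.

**Step 5**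
Reactants: 8 4-benzyloxy-3-methoxybenzaldehyde; 9 (methoxymethyl)triphenylphosphonium chloride
Product: 11 (4-benzyloxy-3-methoxyphenyl)acetaldehyde, via methyl enol ether 10 (not isolated)
Conditions: KOtBu, THF, 0 °C → rt; then 2 M HCl, THF, 40 °C
Reagents that add atoms: water, O
Why: Wittig methoxymethylenation followed by acid hydrolysis of the enol ether in the same flask is the standard one-carbon homologation of an aryl aldehyde to an arylacetaldehyde, and both enol ether isomers converge on one achiral product.

**Step 6**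
Reactants: 7 bromoaryl phosphonate; 11 (4-benzyloxy-3-methoxyphenyl)acetaldehyde
Product: 12 methyl (Z)-2-(4-benzyloxy-3-bromo-5-methoxybenzyl)-4-(4-benzyloxy-3-methoxyphenyl)but-2-enoate
Conditions: KN(SiMe3)2, 18-crown-6, THF, −78 °C
Reagents that add atoms: none
Why: Still–Gennari variant of the Horner–Wadsworth–Emmons olefination: the electron-poor trifluoroethyl phosphonate and the crown-complexed potassium ion make collapse of the kinetic adduct faster than its reversal, so the aldehyde-derived CH2Ar ends up cis to the ester (Z), while −78 °C and a slight deficit of base spare the enolisable aldehyde and the doubly activated C4 hydrogens of the product.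

**Step 7**
Reactants: 12 Z-enoate
Product: 13 (Z)-2-(4-benzyloxy-3-bromo-5-methoxybenzyl)-4-(4-benzyloxy-3-methoxyphenyl)but-2-en-1-ol
Conditions: iBu2AlH, CH2Cl2, −78 °C
Reagents that add atoms: none
Why: 1,2-Reduction of the enoate by two hydride transfers from iBu2AlH gives the allylic alcohol with the Z geometry retained and the aryl bromide intact.

**Step 8**
Reactants: 3 4-benzyloxy-3-bromo-5-methoxybenzaldehyde; 9 (methoxymethyl)triphenylphosphonium chloride
Product: 15 (4-benzyloxy-3-bromo-5-methoxyphenyl)acetaldehyde, via bromo enol ether 14 (not isolated)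
Conditions: KOtBu, THF, 0 °C → rt; then 2 M HCl, THF, 40 °C
Reagents that add atoms: water, O
Why: The same Wittig homologation as in step 5; the aryl bromide is inert to the ylide and to dilute acid.

**Step 9**
Reactants: 16 (4-benzyloxy-3-methoxyphenyl)methanol
Product: 17 4-benzyloxy-3-methoxybenzyl bromide
Conditions: PBr3, CH2Cl2, 0 °C
Reagents that add atoms: phosphorus tribromide, BrP(Br)Br
Why: Benzylic alcohol to bromide through the phosphite ester (SN2), as in step 3.

**Step 10**
Reactants: 17 4-benzyloxy-3-methoxybenzyl bromide; 6 methyl bis(2,2,2-trifluoroethyl)phosphonoacetate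
Product: 18 methyl 3-(4-benzyloxy-3-methoxyphenyl)-2-[bis(2,2,2-trifluoroethoxy)phosphoryl]propanoate (racemic)
Conditions: NaH, DMF, 0 °C → rt (6 in 1.5-fold excess)
Reagents that add atoms: none
Why: SN2 C-alkylation of the phosphonoacetate anion as in step 4; the racemic α-stereocentre is erased in step 11.

**Step 11**
Reactants: 18 aryl phosphonate; 15 (4-benzyloxy-3-bromo-5-methoxyphenyl)acetaldehyde
Product: 19 methyl (Z)-2-(4-benzyloxy-3-methoxybenzyl)-4-(4-benzyloxy-3-bromo-5-methoxyphenyl)but-2-enoate
Conditions: KN(SiMe3)2, 18-crown-6, THF, −78 °C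
Reagents that add atoms: none
Why: Still–Gennari olefination as in step 6 with the two aryl groups exchanged, which again places the aldehyde-derived CH2Ar cis to the ester under kinetic control.

**Step 12**
Reactants: 19 Z-enoate
Product: 20 (Z)-2-(4-benzyloxy-3-methoxybenzyl)-4-(4-benzyloxy-3-bromo-5-methoxyphenyl)but-2-en-1-ol
Conditions: iBu2AlH, CH2Cl2, −78 °C
Reagents that add atoms: none
Why: 1,2-Reduction of the enoate with iBu2AlH as in step 7, with the geometry retained.

**Step 13**
Reactants: 20 bromo allylic alcohol; 13 bromo allylic alcohol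
Product: 22 biaryl bis(Z-allylic alcohol) in which 13 and 20 are joined by a bond between their former C–Br carbons, via pinacol boronate 21 (not isolated)
Conditions: B2pin2 (1.05 equiv), Pd(dppf)Cl2 (5 mol %), KOAc, 1,4-dioxane, 85 °C; then 13, aq K3PO4, 85 °C
Reagents that add atoms: bis(pinacolato)diboron, CC1(C)OB(OC1(C)C)B1OC(C)(C)C(C)(C)O1 (its atoms stand in 21 only)
Why: Miyaura borylation of one aryl bromide and Suzuki–Miyaura cross-coupling with the other in the same flask join two rings that differ only in their side chains, which makes the unsymmetrical linkage unambiguous; the coupling is placed at the allylic alcohol stage because enoates 12 and 19 carry base-labile C4 hydrogens, and no stereo element arises.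

**Step 14**
Reactants: 22 biaryl bis(Z-allylic alcohol)
Product: 23 biaryl bis[(2S,3R)-2,3-epoxy alcohol] in which both olefins of 22 are oxiranes with the C3 arylmethyl cis to CH2OH
Conditions: Ti(OiPr)4 (0.5 equiv), L-(+)-diisopropyl tartrate (0.6 equiv), tBuOOH (5 equiv, decane), 4 Å molecular sieves, CH2Cl2, −20 °C
Reagents that add atoms: tert-butyl hydroperoxide, CC(C)(C)OO
Why: Twofold Sharpless asymmetric epoxidation: each allylic alkoxide binds to the titanium tartrate complex, which transfers the peroxide oxygen to one olefin face regardless of the remote half; L-(+)-tartrate converts Z-allylic alcohols of the nerol type into (2S,3R)-epoxy alcohols, syn addition carries the Z geometry into the cis relation of C3–CH2Ar and CH2OH, and a facial error at either site ends in a separable diastereomer, which should raise the enantiomeric purity of 23.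

**Step 15**
Reactants: 23 biaryl bis[(2S,3R)-2,3-epoxy alcohol]; 24 vinylmagnesium bromide
Product: 25 biaryl bis[(2R,3R)-2,3-bis(arylmethyl)pent-4-ene-1,2-diol]
Conditions: 24 (12 equiv), CuI (0.4 equiv), THF, −30 → 0 °C
Reagents that add atoms: none
Why: Two equivalents of 24 first turn both hydroxyls into magnesium alkoxides; the vinylcuprate formed from CuI then attacks C3 of each oxirane from the side opposite the C3–O bond (SN2-type oxidative addition to a trivalent copper species, then reductive elimination), which forms the C3–vinyl bond and leaves the oxygen on C2 as the tertiary alkoxide. The closest known reaction type is the copper-catalysed Grignard opening of 2-substituted 2,3-epoxy alcohols to 1,2-diols, run here at two remote and independent sites. No ring is closed; two oxiranes are opened. The new stereocentre of each half is set by inversion at the (3R)-oxirane carbon, while C2 keeps its C–O bond and its configuration, so each half emerges (2R,3R), the arrangement that becomes the trans-dibenzyl (3R,4R)-lactone. The step needs C3 over C2 regioselectivity at both sites, and the fully substituted C2, which cannot accept a backside attack, secures it; epoxide migration towards C1 should stay slow for magnesium alkoxides in cold aprotic THF. The large excess of 24 should drive both openings to completion, and the benzyl ethers, methoxy groups and biaryl are inert.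

**Step 16**
Reactants: 25 biaryl bis(pentene-1,2-diol)
Product: 26 biaryl bis[(2R,3R)-2-hydroxy aldehyde] in which both CH2OH groups of 25 are CHO
Conditions: SO3·pyridine, DMSO, Et3N, CH2Cl2, 0 °C
Reagents that add atoms: none
Why: Parikh–Doering activated-DMSO oxidation takes only the primary hydroxyls, cannot oxidise the tertiary carbinols and does not cleave the glycol C–C bond, and the fully substituted α-carbon cannot epimerise.

**Step 17**
Reactants: 26 biaryl bis(2-hydroxy aldehyde)
Product: 27 biaryl bis[(2R,3R)-2-hydroxy acid] in which both CHO groups are CO2H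
Conditions: NaClO2, NaH2PO4, 2-methyl-2-butene, tBuOH–THF–H2O, 0 °C → rt
Reagents that add atoms: sodium chlorite, [Na+].[O-]Cl=O
Why: Pinnick chlorite oxidation of the aldehydes, with 2-methyl-2-butene trapping the hypochlorous acid so that the vinyl groups and the electron-rich arenes are spared.

**Step 18**
Reactants: 27 biaryl bis(2-hydroxy acid)
Product: 29 tetra-O-benzyl ether of the target with both (3R,4R)-lactones closed, via bis(hydroxy acid) 28 (not isolated)
Conditions: O3, CH2Cl2–MeOH, −78 °C (Sudan Red 7B as end-point dye); NaBH4, −78 → 0 °C; then 1 M HCl to pH 2, rt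
Reagents that add atoms: ozone, [O-][O+]=O
Why: Ozonolysis of the terminal vinyl groups, which react ahead of the alkoxyarenes, is followed by borohydride reduction of the peroxidic products while the acids rest as inert carboxylates; acidification then triggers 5-exo-trig lactonisation of both γ-hydroxy acids without touching a stereocentre.

**Step 19**
Reactants: 29 tetra-O-benzyl ether
Product: 30 target CNP0218652.1
Conditions: H2 (1 atm), Pd/C (10 %), EtOAc–MeOH, rt
Reagents that add atoms: none
Why: Catalytic hydrogenolysis of the four aryl benzyl ethers; the lactones, the non-benzylic tertiary alcohols and the biaryl are not affected.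

**Compound list**
1 | 5-bromovanillin | COc1cc(C=O)cc(Br)c1O | starting material
2 | benzyl bromide | BrCc1ccccc1 | starting material
3 | 4-benzyloxy-3-bromo-5-methoxybenzaldehyde | COc1cc(C=O)cc(Br)c1OCc1ccccc1 | intermediate
4 | (4-benzyloxy-3-bromo-5-methoxyphenyl)methanol | COc1cc(CO)cc(Br)c1OCc1ccccc1 | intermediate
5 | 4-benzyloxy-3-bromo-5-methoxybenzyl bromide | COc1cc(CBr)cc(Br)c1OCc1ccccc1 | intermediate
6 | methyl bis(2,2,2-trifluoroethyl)phosphonoacetate | COC(=O)CP(=O)(OCC(F)(F)F)OCC(F)(F)F | starting material
7 | methyl 3-(4-benzyloxy-3-bromo-5-methoxyphenyl)-2-[bis(2,2,2-trifluoroethoxy)phosphoryl]propanoate (racemic) | COC(=O)C(Cc1cc(OC)c(OCc2ccccc2)c(Br)c1)P(=O)(OCC(F)(F)F)OCC(F)(F)F | intermediate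
8 | 4-benzyloxy-3-methoxybenzaldehyde (O-benzylvanillin) | COc1cc(C=O)ccc1OCc1ccccc1 | starting material
9 | (methoxymethyl)triphenylphosphonium chloride | COC[P+](c1ccccc1)(c1ccccc1)c1ccccc1.[Cl-] | starting material
10 | 1-benzyloxy-2-methoxy-4-(2-methoxyethenyl)benzene (E/Z mixture) | COC=Cc1ccc(OCc2ccccc2)c(OC)c1 | intermediate
11 | (4-benzyloxy-3-methoxyphenyl)acetaldehyde | COc1cc(CC=O)ccc1OCc1ccccc1 | intermediate
12 | methyl (Z)-2-(4-benzyloxy-3-bromo-5-methoxybenzyl)-4-(4-benzyloxy-3-methoxyphenyl)but-2-enoate | COC(=O)/C(Cc1cc(OC)c(OCc2ccccc2)c(Br)c1)=C\Cc1ccc(OCc2ccccc2)c(OC)c1 | intermediate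
13 | (Z)-2-(4-benzyloxy-3-bromo-5-methoxybenzyl)-4-(4-benzyloxy-3-methoxyphenyl)but-2-en-1-ol | OC/C(Cc1cc(OC)c(OCc2ccccc2)c(Br)c1)=C\Cc1ccc(OCc2ccccc2)c(OC)c1 | intermediate
14 | 2-benzyloxy-1-bromo-3-methoxy-5-(2-methoxyethenyl)benzene (E/Z mixture) | COC=Cc1cc(OC)c(OCc2ccccc2)c(Br)c1 | intermediate
15 | (4-benzyloxy-3-bromo-5-methoxyphenyl)acetaldehyde | COc1cc(CC=O)cc(Br)c1OCc1ccccc1 | intermediate
16 | (4-benzyloxy-3-methoxyphenyl)methanol | COc1cc(CO)ccc1OCc1ccccc1 | starting material
17 | 4-benzyloxy-3-methoxybenzyl bromide | COc1cc(CBr)ccc1OCc1ccccc1 | intermediate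
18 | methyl 3-(4-benzyloxy-3-methoxyphenyl)-2-[bis(2,2,2-trifluoroethoxy)phosphoryl]propanoate (racemic) | COC(=O)C(Cc1ccc(OCc2ccccc2)c(OC)c1)P(=O)(OCC(F)(F)F)OCC(F)(F)F | intermediate
19 | methyl (Z)-2-(4-benzyloxy-3-methoxybenzyl)-4-(4-benzyloxy-3-bromo-5-methoxyphenyl)but-2-enoate | COC(=O)/C(Cc1ccc(OCc2ccccc2)c(OC)c1)=C\Cc1cc(OC)c(OCc2ccccc2)c(Br)c1 | intermediate
20 | (Z)-2-(4-benzyloxy-3-methoxybenzyl)-4-(4-benzyloxy-3-bromo-5-methoxyphenyl)but-2-en-1-ol | OC/C(Cc1ccc(OCc2ccccc2)c(OC)c1)=C\Cc1cc(OC)c(OCc2ccccc2)c(Br)c1 | intermediate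
21 | pinacol boronate of 20 (Bpin in place of Br) | OC/C(Cc1ccc(OCc2ccccc2)c(OC)c1)=C\Cc1cc(OC)c(OCc2ccccc2)c(B2OC(C)(C)C(C)(C)O2)c1 | intermediate
22 | biaryl bis(Z-allylic alcohol) | COc1cc(C/C=C(\CO)Cc2cc(OC)c(OCc3ccccc3)c(-c3cc(C/C=C(\CO)Cc4ccc(OCc5ccccc5)c(OC)c4)cc(OC)c3OCc3ccccc3)c2)ccc1OCc1ccccc1 | intermediate
23 | biaryl bis[(2S,3R)-2,3-epoxy alcohol] | COc1cc(C[C@H]2O[C@]2(CO)Cc2cc(OC)c(OCc3ccccc3)c(-c3cc(C[C@H]4O[C@]4(CO)Cc4ccc(OCc5ccccc5)c(OC)c4)cc(OC)c3OCc3ccccc3)c2)ccc1OCc1ccccc1 | intermediate
24 | vinylmagnesium bromide | C=C[Mg]Br | starting material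
25 | biaryl bis[(2R,3R)-2,3-bis(arylmethyl)pent-4-ene-1,2-diol] | COc1cc(C[C@@H]([C@@](O)(CO)Cc2cc(OC)c(OCc3ccccc3)c(-c3cc(C[C@@H]([C@@](O)(CO)Cc4ccc(OCc5ccccc5)c(OC)c4)C=C)cc(OC)c3OCc3ccccc3)c2)C=C)ccc1OCc1ccccc1 | intermediate
26 | biaryl bis[(2R,3R)-2-hydroxy aldehyde] | COc1cc(C[C@@H]([C@@](O)(C=O)Cc2cc(OC)c(OCc3ccccc3)c(-c3cc(C[C@@H]([C@@](O)(C=O)Cc4ccc(OCc5ccccc5)c(OC)c4)C=C)cc(OC)c3OCc3ccccc3)c2)C=C)ccc1OCc1ccccc1 | intermediate
27 | biaryl bis[(2R,3R)-2-hydroxy acid] | COc1cc(C[C@@H]([C@@](O)(C(=O)O)Cc2cc(OC)c(OCc3ccccc3)c(-c3cc(C[C@@H]([C@@](O)(C(=O)O)Cc4ccc(OCc5ccccc5)c(OC)c4)C=C)cc(OC)c3OCc3ccccc3)c2)C=C)ccc1OCc1ccccc1 | intermediate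
28 | biaryl bis[(2R,3R)-2,4-dihydroxy acid] | COc1cc(C[C@@H]([C@@](O)(C(=O)O)Cc2cc(OC)c(OCc3ccccc3)c(-c3cc(C[C@@H]([C@@](O)(C(=O)O)Cc4ccc(OCc5ccccc5)c(OC)c4)CO)cc(OC)c3OCc3ccccc3)c2)CO)ccc1OCc1ccccc1 | intermediate
29 | tetra-O-benzyl ether of the target, both lactones (3R,4R) | COc1cc(C[C@@H]2COC(=O)[C@@]2(O)Cc2cc(OC)c(OCc3ccccc3)c(-c3cc(C[C@@H]4COC(=O)[C@@]4(O)Cc4ccc(OCc5ccccc5)c(OC)c4)cc(OC)c3OCc3ccccc3)c2)ccc1OCc1ccccc1 | intermediate
30 | CNP0218652.1, both lactones (3R,4R) | COc1cc(C[C@@H]2COC(=O)[C@@]2(O)Cc2cc(OC)c(O)c(-c3cc(C[C@@H]4COC(=O)[C@@]4(O)Cc4ccc(O)c(OC)c4)cc(OC)c3O)c2)ccc1O | target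

**Total step count:** 19.
**Longest linear sequence:** 13 steps from 5-bromovanillin (steps 1, 2, 3, 4, 6, 7, 13, 14, 15, 16, 17, 18, 19).

**Steps most likely to fail**

1. **Step 15.** Substitution at C3, which lies next to a fully substituted carbon, may be slow. Opening by bromide, Lewis-acid-induced rearrangement of the trisubstituted oxirane or epoxide migration could then overtake C–C bond formation, or one of the two sites could stay unreacted.
   - The fallback sets out from 23 and comes back at 25. It keeps the C3–C bond but changes the nucleophile class and the mode of delivery.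
   - Diethyl[(trimethylsilyl)ethynyl]aluminium (Me3SiC≡CLi and Et2AlCl, toluene, 0 °C) first forms the aluminium alkoxide of each free hydroxyl. This activates the oxirane and steers the slim sp-carbon nucleophile to C3 with inversion, giving the bis(trimethylsilylalkyne) tetraol F1.
   - K2CO3 in MeOH removes silicon to give the bis(terminal alkyne) tetraol F2.
   - Semihydrogenation over Pd/CaCO3 poisoned with Pb(OAc)2, with quinoline, gives 25.

2. **Step 14.** Z-substituted allylic alcohols are the slow class of substrates for the titanium tartrate catalyst and show the weakest facial selectivity, and the step has to succeed at two sites.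
   - The fallback sets out from 22 and comes back at 23 in one operation. It replaces hydroxyl-directed metal catalysis by non-directed dioxirane catalysis (Shi epoxidation), for which trisubstituted olefins are the best substrate class.
   - Conditions: the ketone derived from D-fructose, KHSO5 (as 2KHSO5·KHSO4·K2SO4), K2CO3 buffer at pH 10.5, MeCN–dimethoxymethane–H2O, 0 °C.
   - By the spiro transition-state model this ketone gives the R configuration at the CH carbon of trisubstituted olefins, which is the (2S,3R) sense needed here.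
   - No compound outside the list is made (F0).

3. **Step 6.** The phosphonate anion may enolise the arylacetaldehyde, the bulky α-substituent may erode the Z selectivity, and base may move the double bond into conjugation with the arene. Step 11 shares these hazards.
   - The fallback sets out from 17, uses 5, and comes back at 13. It fixes the geometry by a syn addition to an alkyne instead of an olefination.
   - The bromomagnesium dianion of propargyl alcohol (EtMgBr, THF) is benzylated at carbon by 17 under CuCl catalysis to give 4-(4-benzyloxy-3-methoxyphenyl)but-2-yn-1-ol F3.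
   - Syn hydrostannation catalysed by Pd(PPh3)2Cl2 with Bu3SnH, steered to the carbon next to the carbinol, gives (E)-4-(4-benzyloxy-3-methoxyphenyl)-2-(tributylstannyl)but-2-en-1-ol F4. In F4, H and Sn are cis, so CH2Ar already stands cis to CH2OH.
   - Stille coupling of F4 with the benzylic C–Br bond of 5 (Pd(PPh3)4, CuI, DMF, 40 °C), which should react ahead of the aryl C–Br bond, replaces tin with retention and gives 13.

**Further compounds**
F1 | step 15 | biaryl bis[(2R,3R)-2,3-bis(arylmethyl)-5-(trimethylsilyl)pent-4-yne-1,2-diol] | COc1cc(C[C@@H]([C@@](O)(CO)Cc2cc(OC)c(OCc3ccccc3)c(-c3cc(C[C@@H]([C@@](O)(CO)Cc4ccc(OCc5ccccc5)c(OC)c4)C#C[Si](C)(C)C)cc(OC)c3OCc3ccccc3)c2)C#C[Si](C)(C)C)ccc1OCc1ccccc1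
F2 | step 15 | biaryl bis[(2R,3R)-2,3-bis(arylmethyl)pent-4-yne-1,2-diol] | COc1cc(C[C@@H]([C@@](O)(CO)Cc2cc(OC)c(OCc3ccccc3)c(-c3cc(C[C@@H]([C@@](O)(CO)Cc4ccc(OCc5ccccc5)c(OC)c4)C#C)cc(OC)c3OCc3ccccc3)c2)C#C)ccc1OCc1ccccc1
F0 | step 14 | none | none
F3 | step 6 | 4-(4-benzyloxy-3-methoxyphenyl)but-2-yn-1-ol | OCC#CCc1ccc(OCc2ccccc2)c(OC)c1
F4 | step 6 | (E)-4-(4-benzyloxy-3-methoxyphenyl)-2-(tributylstannyl)but-2-en-1-ol | OC/C([Sn](CCCC)(CCCC)CCCC)=C\Cc1ccc(OCc2ccccc2)c(OC)c1
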